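Remark (assumption): the target SMILES contains no stereocentre and its diaryl ether bonds rotate freely, so the compound is achiral and "single enantiomer" sets no stereochemical task. Racemic sp3 centres occur only in 12, 14 and 16 and are erased on aromatisation.

## Structural features

The target (C18H14O11) is a linear triaryl diether of three polyhydroxybenzene rings. Ring P is a phloroglucinol ring (P1, P3, P5 = C–OH; P4, P6 = C–H) whose P2 carries the ether oxygen to Q1; ring Q is the central ring (Q1–O–P2, Q2–O–R1, Q3/Q4/Q5 = C–OH, Q6 = C–H); ring R is a 3,4,5-trihydroxyphenyl ring bound through R1–O to Q2 (R2, R6 = C–H). The nine free phenols, and above all the two pyrogallol arrays (Q3–Q5 and R3–R5), autoxidise readily to o-quinones, especially in base, so the hydroxyl groups must be freed last and handled under inert gas. The R1–O–Q2 ether is ordinary on the ring R side (two ortho C–H) and becomes easy if Q1 carries an electron-withdrawing group while it is formed. The real difficulty is the P2–O–Q1 ether: P2 lies between two oxygenated carbons and Q1 lies next to the aryloxy-bearing Q2, so this is a tri-ortho-substituted ether between two π-excessive rings, the worst case for any aryl C–O coupling. Ring Q adds the demand of five contiguous oxygens in three different roles. The feature that the key step exploits is the oxygen pattern of ring P: P1, P3 and P5 carry oxygen, P4 and P6 hydrogen, and P2 the ether oxygen. This is exactly the pattern generated when the two carbons of an aryloxyketene (P1 = C=O, P2 = CH–OAr) are combined with two molecules of an alkoxyethyne (P4≡P3–OR and P6≡P5–OR). Hence the P2–O bond can be made by O-alkylation at an sp3 carbon before ring P exists, and ring P can then be built around it.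

## Logic of the disconnections

18 ⇒ 17. The eight O–alkyl bonds are cut (six O–CH3 on rings Q and R, two O–CH2CH3 on ring P). The free polyphenol cannot be carried through the route, and an all-alkyl protecting scheme lets one reagent free every hydroxyl at the end. The gain is a neutral, lipophilic, air-stable precursor. The forward step must cleave methyl and ethyl aryl ethers without touching the two diaryl ether bonds.

17 ⇒ 12 + 9 (key disconnection). The ring P bonds P4–P5 and P6–P1 are cut, which removes the two-carbon unit P5–P6, and the P1–P2 bond is returned to a four-membered ring in which P1 is bonded to P4. In one sentence: ring P is not coupled to the ether oxygen but grown on it, by thermal benzannulation of cyclobutenone 12 with alkyne 9. That sentence does not describe the aryl C–O coupling route (test 1), and the step makes the arene that contains the hardest atom of the target, P2, with all three ring P oxygens in place (test 2). The gain is the step from a tetrasubstituted arene to a four-membered ring plus a commercial C2 unit. The forward step needs a regiospecific ketene–alkyne [2+2] and a thermal cascade that outruns the side reactions of the ketene.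

12 ⇒ 8 + 9. The four-membered ring bonds P1–P4 and P2–P3 are cut ([2+2] retron of a ketene and an alkoxyalkyne). This takes the ring back to an aryloxyacetic acid, so that the six carbons of ring P come from one acetic acid unit and two molecules of 9. The forward step must generate the ketene without acylating the electron-rich rings and capture it with 9 faster than it dimerises.

8 ⇒ 5 + 6. The O–CH2 bond between the Q1 oxygen and P2 is cut. This is the bond that is the hindered diaryl ether in the target; here it is an SN2 alkylation at a primary carbon. The forward step is undemanding.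

5 ⇒ 3. The Q1–OH bond is traced back to a Q1–CHO group (Dakin retron). The formyl group is chosen because it activates the neighbouring Q2–Br for the preceding coupling and is then itself converted into the Q1 oxygen. The forward step requires aryl rather than hydride migration.

3 ⇒ 1 + 2. The Q2–O aryl bond is cut. The phenol partner 2 has two free ortho positions and the bromide 1 is activated by its ortho-formyl group; both are commercial. The forward step is a copper-catalysed coupling at a di-ortho-substituted but activated bromide.

## Other disconnections considered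

Alternative 1: (the first that comes to mind) Both aryl C–O bonds are cut as copper-mediated unions. After steps 1 and 2, phenol 5 would be coupled with 2-iodo-1,3,5-trimethoxybenzene A1 to give the nonamethyl ether A2, which would then be demethylated. This is two steps shorter on paper. It is not preferred because its key coupling attacks the hard bond head-on. It would have to form a tri-ortho-substituted ether from an iodide flanked by two methoxy groups and a phenoxide flanked by an aryloxy group, both partners being electron-rich. Oxidative addition at copper should then be slow, and protodeiodination and phenol oxidation are expected to compete. The chosen plan makes the same bond by SN2 at a primary carbon.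

Alternative 2: The same P2–O bond is cut, but with reversed polarity at P2, as a carbenoid O–H insertion. Rh(II)-catalysed decomposition of 2-diazocyclohexane-1,3-dione A3 in the presence of phenol 5 would give the 2-aryloxy-1,3-dione A4, and dehydrogenative aromatisation would give the resorcinol A5. The chosen plan is preferred on structure and step economy: ring P would arrive one oxygen short. An oxygen at P5 cannot be carried through, because a 5-alkoxy group on the dione is β to both carbonyls and would be eliminated on aromatisation. The P5 hydroxyl would have to be added afterwards by protection, sterically directed C–H borylation and oxidation, at least three more steps. The aromatisation of A4 would also need an oxidant in the presence of two very electron-rich rings.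

Alternative 3: Ring P is cut at P1–P2 as a polyketide-type Claisen cyclisation. Ester 7 would be acylated onto the dianion of methyl acetoacetate to give the 6-aryloxy-3,5-dioxohexanoate A6, and base would close this to the 2-aryloxyphloroglucinol A7, followed by demethylation. The step count equals that of the chosen plan. The chosen plan is preferred on mechanism: the carbon that must act as nucleophile (P2, α to the aryloxy group) is the least acidic of three methylene groups in A6. Base deprotonates the two 1,3-dicarbonyl positions first and thereby turns the ester into a poor electrophile. O-acylation to a 4-hydroxy-2-pyranone and retro-Claisen fragmentation are expected to be easier exits. In the benzannulation the regiochemistry is fixed by ketene/ynol ether polarity and no competing heterocycle is available.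

Key step: step 5

## Steps

Abbreviation: ArO– = 3,4,5-trimethoxy-2-(3,4,5-trimethoxyphenoxy)phenoxy (rings Q and R as their methyl ethers, bound through the Q1 oxygen).

Step 1
Reactants: 1 2-bromo-3,4,5-trimethoxybenzaldehyde; 2 3,4,5-trimethoxyphenol
Product: 3 3,4,5-trimethoxy-2-(3,4,5-trimethoxyphenoxy)benzaldehyde
Conditions: CuI (10 mol %), picolinic acid (20 mol %), K3PO4 (2 equiv), DMSO, 90 °C, Ar
Reagents that add atoms: none
Why: Ullmann-type copper-catalysed diaryl ether synthesis; the ortho-formyl group activates the C–Br bond and the phenol partner has two free ortho positions, so the only hindered partner is the activated one.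

Step 2
Reactants: 3 3,4,5-trimethoxy-2-(3,4,5-trimethoxyphenoxy)benzaldehyde
Product: 5 3,4,5-trimethoxy-2-(3,4,5-trimethoxyphenoxy)phenol, via aryl formate 4 (not isolated)
Conditions: mCPBA (1.3 equiv), CH2Cl2, 0 °C to rt; then K2CO3 (cat.), MeOH, rt
Reagents that add atoms: mCPBA (3-chloroperoxybenzoic acid), O=C(OO)c1cccc(Cl)c1
Why: Baeyer–Villiger (Dakin-type) oxidation; the aryl group, made electron-rich by its ortho-aryloxy and para-methoxy substituents, should migrate in preference to hydride, and the formate 4 is methanolysed to the phenol.

Step 3
Reactants: 5 3,4,5-trimethoxy-2-(3,4,5-trimethoxyphenoxy)phenol; 6 ethyl bromoacetate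
Product: 8 2-[3,4,5-trimethoxy-2-(3,4,5-trimethoxyphenoxy)phenoxy]acetic acid, via ethyl ester 7 (not isolated)
Conditions: K2CO3 (1.5 equiv), DMF, rt; then LiOH, THF/H2O, rt; then 1 M HCl
Reagents that add atoms: lithium hydroxide, [Li+].[OH-]
Why: Williamson ether synthesis (SN2 at a primary α-bromo ester) followed by saponification; this makes the Q1–O–P2 bond at an sp3 carbon, where the ortho substituents of ring Q hardly matter.

Step 4
Reactants: 8 2-[3,4,5-trimethoxy-2-(3,4,5-trimethoxyphenoxy)phenoxy]acetic acid; 9 ethoxyethyne
Product: 12 3-ethoxy-4-[3,4,5-trimethoxy-2-(3,4,5-trimethoxyphenoxy)phenoxy]cyclobut-2-en-1-one (racemic), via acid chloride 10 (not isolated), via aryloxyketene 11 (not isolated)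
Conditions: 1-chloro-N,N,2-trimethylprop-1-en-1-amine (1.1 equiv), CH2Cl2, 0 °C to rt; then 9 (5 equiv), Et3N (1.5 equiv, slow addition), CH2Cl2, 0 °C to rt
Reagents that add atoms: none
Why: Neutral acid chloride formation, dehydrochlorination to the aryloxyketene and ketene–ynol ether [2+2] cycloaddition; the nucleophilic CH terminus of 9 should bond to the ketene carbonyl carbon (P1–P4) and its C–OEt terminus to the aryloxy-bearing carbon (P2–P3). The new sp3 centre at P2 is formed as a racemate and is erased in step 5.

Step 5
Reactants: 12 3-ethoxy-4-[3,4,5-trimethoxy-2-(3,4,5-trimethoxyphenoxy)phenoxy]cyclobut-2-en-1-one; 9 ethoxyethyne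
Product: 17 3,5-diethoxy-2-[3,4,5-trimethoxy-2-(3,4,5-trimethoxyphenoxy)phenoxy]phenol, via vinylketene 13 (not isolated), via alkenylcyclobutenone 14 (not isolated), via dienylketene 15 (not isolated), via cyclohexadienone 16 (not isolated)
Conditions: 9 (4 equiv), toluene (0.05 M), 80 °C, sealed tube, Ar
Reagents that add atoms: none
Why: Danheiser benzannulation (cyclobutenone plus alkynyl ether), the closest known reaction type being the thermal union of cyclobutenones with alkoxy- or siloxyalkynes to resorcinol monoethers; the 3-ethoxy group of 12 turns that pattern into the phloroglucinol pattern. At 80 °C 12 should open by conrotatory 4π-electrocyclic cleavage of the P1–P2 bond, the aryloxy donor at the sp3 carbon rotating outwards, to vinylketene 13. Ethoxyethyne 9 then adds across the ketene C=C in a [2+2] cycloaddition whose regiochemistry is fixed by polarity: its nucleophilic CH terminus (P6) bonds to the electrophilic ketene carbon P1 and its C–OEt terminus (P5) to P4, giving 14. A second, reversible 4π ring opening (cleavage of P1–P4) gives dienylketene 15, and the rotamer with the ketene and alkenyl arms cis closes ring P by thermal disrotatory 6π-electrocyclisation (P1–P2 bond) to dienone 16, which tautomerises irreversibly to phenol 17. No stereocentre is set: the sp3 centres of 12, 14 and 16 are racemic and vanish on aromatisation. The step needs (i) the regiochemistry of the [2+2], secured by the ynol ether/ketene polarisation, which places the new OEt at P5 para to the ether oxygen, and (ii) capture of 13 by 9 in preference to dimerisation or O-acylation of 17, secured by excess 9 and dilution. The aromatic stabilisation gained in the last event makes the cascade irreversible and funnels the reversible ring openings to 17.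

Step 6
Reactants: 17 3,5-diethoxy-2-[3,4,5-trimethoxy-2-(3,4,5-trimethoxyphenoxy)phenoxy]phenol
Product: 18 5-(2,4,6-trihydroxyphenoxy)-4-(3,4,5-trihydroxyphenoxy)benzene-1,2,3-triol (CNP0018317.0)
Conditions: BBr3 (14 equiv), CH2Cl2, −78 °C to rt, Ar; MeOH then H2O, 0 °C; degassed solvents, reversed-phase chromatography
Reagents that add atoms: none
Why: Lewis acid-mediated cleavage of aryl alkyl ethers with BBr3 (bromide attacks the O-alkyl carbon of the borane-complexed ether); methyl and ethyl ethers should both cleave, whereas the diaryl ether bonds offer no sp3 carbon for bromide attack and should survive.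

## Compound list

1 | 2-bromo-3,4,5-trimethoxybenzaldehyde | O=Cc1cc(OC)c(OC)c(OC)c1Br | starting material
2 | 3,4,5-trimethoxyphenol | COc1cc(O)cc(OC)c1OC | starting material
3 | 3,4,5-trimethoxy-2-(3,4,5-trimethoxyphenoxy)benzaldehyde | O=Cc1cc(OC)c(OC)c(OC)c1Oc1cc(OC)c(OC)c(OC)c1 | intermediate
4 | 3,4,5-trimethoxy-2-(3,4,5-trimethoxyphenoxy)phenyl formate | O=COc1cc(OC)c(OC)c(OC)c1Oc1cc(OC)c(OC)c(OC)c1 | intermediate
5 | 3,4,5-trimethoxy-2-(3,4,5-trimethoxyphenoxy)phenol | Oc1cc(OC)c(OC)c(OC)c1Oc1cc(OC)c(OC)c(OC)c1 | intermediate
6 | ethyl bromoacetate | CCOC(=O)CBr | starting material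
7 | ethyl 2-[3,4,5-trimethoxy-2-(3,4,5-trimethoxyphenoxy)phenoxy]acetate | CCOC(=O)COc1cc(OC)c(OC)c(OC)c1Oc1cc(OC)c(OC)c(OC)c1 | intermediate
8 | 2-[3,4,5-trimethoxy-2-(3,4,5-trimethoxyphenoxy)phenoxy]acetic acid | OC(=O)COc1cc(OC)c(OC)c(OC)c1Oc1cc(OC)c(OC)c(OC)c1 | intermediate
9 | ethoxyethyne (ethoxyacetylene) | CCOC#C | starting material
10 | 2-[3,4,5-trimethoxy-2-(3,4,5-trimethoxyphenoxy)phenoxy]acetyl chloride | ClC(=O)COc1cc(OC)c(OC)c(OC)c1Oc1cc(OC)c(OC)c(OC)c1 | intermediate
11 | 2-[3,4,5-trimethoxy-2-(3,4,5-trimethoxyphenoxy)phenoxy]ethen-1-one (aryloxyketene) | O=C=COc1cc(OC)c(OC)c(OC)c1Oc1cc(OC)c(OC)c(OC)c1 | intermediate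
12 | 3-ethoxy-4-[3,4,5-trimethoxy-2-(3,4,5-trimethoxyphenoxy)phenoxy]cyclobut-2-en-1-one (racemic) | CCOC1=CC(=O)C1Oc1cc(OC)c(OC)c(OC)c1Oc1cc(OC)c(OC)c(OC)c1 | intermediate
13 | (3Z)-3-ethoxy-4-(ArO)buta-1,3-dien-1-one (vinylketene; ArO trans to the ketene-bearing carbon) | O=C=C/C(OCC)=C/Oc1cc(OC)c(OC)c(OC)c1Oc1cc(OC)c(OC)c(OC)c1 | intermediate
14 | 3-ethoxy-4-[(Z)-1-ethoxy-2-(ArO)ethenyl]cyclobut-2-en-1-one (racemic) | CCOC1=CC(=O)C1/C(OCC)=C/Oc1cc(OC)c(OC)c(OC)c1Oc1cc(OC)c(OC)c(OC)c1 | intermediate
15 | (3E,5Z)-3,5-diethoxy-6-(ArO)hexa-1,3,5-trien-1-one (dienylketene; ketene and alkenyl arms cis across the central C=C) | O=C=C/C(OCC)=C\C(OCC)=C\Oc1cc(OC)c(OC)c(OC)c1Oc1cc(OC)c(OC)c(OC)c1 | intermediate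
16 | 3,5-diethoxy-6-(ArO)cyclohexa-2,4-dien-1-one (racemic) | CCOC1=CC(=O)C(Oc2cc(OC)c(OC)c(OC)c2Oc2cc(OC)c(OC)c(OC)c2)C(OCC)=C1 | intermediate
17 | 3,5-diethoxy-2-[3,4,5-trimethoxy-2-(3,4,5-trimethoxyphenoxy)phenoxy]phenol | CCOc1cc(O)c(Oc2cc(OC)c(OC)c(OC)c2Oc2cc(OC)c(OC)c(OC)c2)c(OCC)c1 | intermediate
18 | 5-(2,4,6-trihydroxyphenoxy)-4-(3,4,5-trihydroxyphenoxy)benzene-1,2,3-triol (CNP0018317.0, achiral) | Oc1cc(O)c(Oc2cc(O)c(O)c(O)c2Oc2cc(O)c(O)c(O)c2)c(O)c1 | target

## Step count and least certain steps

Total step count: 6. Longest linear sequence: 6 steps (from 1 or 2 to 18).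

Step 5 (key step). What may go wrong: the electron-rich vinylketene may dimerise or oligomerise, or be captured by the phenolic product through O-acylation, faster than it undergoes the [2+2] with the alkyne. The ring opening of a vinylogous-ester cyclobutenone may also require a temperature at which the alkyne itself decomposes by retro-ene loss of ethylene. Any O-acylated product can be returned to the phenol by basic methanolysis of the crude mixture, and a syringe-pump addition of 12 to hot 9 keeps the ketene concentration low. Fallback (sets out from 5, comes back at 18): copper-catalysed Ullmann coupling of 5 with 2-iodo-1,3,5-trimethoxybenzene A1 (CuI, N,N-dimethylglycine, Cs2CO3, dioxane, 110 °C) would give 1,2,3-trimethoxy-4-(3,4,5-trimethoxyphenoxy)-5-(2,4,6-trimethoxyphenoxy)benzene F1 (the structure labelled A2 above). Treatment of F1 with BBr3 as in step 6 would give 18. This route accepts the hindered aryl C–O coupling that the main route avoids.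

Step 4. What may go wrong: dimerisation of the aryloxyketene, intramolecular Friedel–Crafts acylation of ring Q at Q6 by the acid chloride (ring closure to a benzofuranone), or acid-induced polymerisation of the alkyne by amine hydrochloride. Fallback (sets out from ester 7, isolated after the first half of step 3 instead of being saponified, and comes back at 18): acylation of the dianion of methyl acetoacetate (NaH, then n-BuLi, THF, 0 °C) by 7 would give methyl 3,5-dioxo-6-[3,4,5-trimethoxy-2-(3,4,5-trimethoxyphenoxy)phenoxy]hexanoate F2. Intramolecular Claisen condensation (NaOMe, MeOH, 65 °C) would close ring P to 2-[3,4,5-trimethoxy-2-(3,4,5-trimethoxyphenoxy)phenoxy]benzene-1,3,5-triol F3, and BBr3 as in step 6 would convert F3 into 18.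

Step 6. What may go wrong: incomplete cleavage of eight ether groups, because boron chelation between neighbouring oxygens slows the later cleavages, and autoxidation of the pyrogallol arrays of rings Q and R during work-up and chromatography. Fallback (sets out from 17, comes back at 18), a derivatise-purify-release sequence: after the BBr3 treatment the crude polyphenol is acetylated (Ac2O, pyridine, DMAP cat.) to 5-(2,4,6-triacetoxyphenoxy)-4-(3,4,5-triacetoxyphenoxy)benzene-1,2,3-triyl triacetate F4. F4 is air-stable and can be separated on silica from partially alkylated congeners. Acid-catalysed methanolysis (HCl generated from AcCl, degassed MeOH, Ar) then releases 18.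

Step 1. What may go wrong: slow oxidative addition at the di-ortho-substituted bromide, leading to protodebromination or copper-mediated oxidation of the electron-rich phenol, and base-induced side reactions of the aldehyde in hot DMSO. Fallback with reversed polarity (sets out from 1, comes back at 3): copper-catalysed hydroxylation of 1 (CuI, 8-hydroxyquinoline, KOH, DMSO/H2O, 100 °C) would give 2-hydroxy-3,4,5-trimethoxybenzaldehyde F5. Chan–Lam coupling of F5 with (3,4,5-trimethoxyphenyl)boronic acid (Cu(OAc)2, pyridine, 4 Å molecular sieves, air, CH2Cl2, rt) would give 3; the aryl group is then delivered from boron and no oxidative addition into a hindered halide is required.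

## Further compounds

F1 | step 5 | 1,2,3-trimethoxy-4-(3,4,5-trimethoxyphenoxy)-5-(2,4,6-trimethoxyphenoxy)benzene | COc1cc(OC)c(Oc2cc(OC)c(OC)c(OC)c2Oc2cc(OC)c(OC)c(OC)c2)c(OC)c1
F2 | step 4 | methyl 3,5-dioxo-6-[3,4,5-trimethoxy-2-(3,4,5-trimethoxyphenoxy)phenoxy]hexanoate | COC(=O)CC(=O)CC(=O)COc1cc(OC)c(OC)c(OC)c1Oc1cc(OC)c(OC)c(OC)c1
F3 | step 4 | 2-[3,4,5-trimethoxy-2-(3,4,5-trimethoxyphenoxy)phenoxy]benzene-1,3,5-triol | Oc1cc(O)c(Oc2cc(OC)c(OC)c(OC)c2Oc2cc(OC)c(OC)c(OC)c2)c(O)c1
F4 | step 6 | 5-(2,4,6-triacetoxyphenoxy)-4-(3,4,5-triacetoxyphenoxy)benzene-1,2,3-triyl triacetate | CC(=O)Oc1cc(OC(C)=O)c(Oc2cc(OC(C)=O)c(OC(C)=O)c(OC(C)=O)c2Oc2cc(OC(C)=O)c(OC(C)=O)c(OC(C)=O)c2)c(OC(C)=O)c1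
F5 | step 1 | 2-hydroxy-3,4,5-trimethoxybenzaldehyde | O=Cc1cc(OC)c(OC)c(OC)c1O
A1 | alternative 1 | 2-iodo-1,3,5-trimethoxybenzene | COc1cc(OC)c(I)c(OC)c1
A2 | alternative 1 | 1,2,3-trimethoxy-4-(3,4,5-trimethoxyphenoxy)-5-(2,4,6-trimethoxyphenoxy)benzene | COc1cc(OC)c(Oc2cc(OC)c(OC)c(OC)c2Oc2cc(OC)c(OC)c(OC)c2)c(OC)c1
A3 | alternative 2 | 2-diazocyclohexane-1,3-dione | [N-]=[N+]=C1C(=O)CCCC1=O
A4 | alternative 2 | 2-[3,4,5-trimethoxy-2-(3,4,5-trimethoxyphenoxy)phenoxy]cyclohexane-1,3-dione | O=C1CCCC(=O)C1Oc1cc(OC)c(OC)c(OC)c1Oc1cc(OC)c(OC)c(OC)c1
A5 | alternative 2 | 2-[3,4,5-trimethoxy-2-(3,4,5-trimethoxyphenoxy)phenoxy]benzene-1,3-diol | Oc1cccc(O)c1Oc1cc(OC)c(OC)c(OC)c1Oc1cc(OC)c(OC)c(OC)c1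
A6 | alternative 3 | methyl 3,5-dioxo-6-[3,4,5-trimethoxy-2-(3,4,5-trimethoxyphenoxy)phenoxy]hexanoate | COC(=O)CC(=O)CC(=O)COc1cc(OC)c(OC)c(OC)c1Oc1cc(OC)c(OC)c(OC)c1
A7 | alternative 3 | 2-[3,4,5-trimethoxy-2-(3,4,5-trimethoxyphenoxy)phenoxy]benzene-1,3,5-triol | Oc1cc(O)c(Oc2cc(OC)c(OC)c(OC)c2Oc2cc(OC)c(OC)c(OC)c2)c(O)c1
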